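## The problem

Target 22 is a 4-methylcyclohex-3-ene whose three neighbouring sp3 carbons each carry an oxygenated arene. In the numbering used here, C1 bears the ketone carbon C7 that is bonded to ring A (2,4-dihydroxy-3-prenylphenyl). C2 bears ring B (a 2,6-dihydroxyphenyl ring that also carries the (E)-cinnamoyl chain ending in ring D, 2,4-dihydroxyphenyl), C3=C4 is the alkene with the methyl on C4, C5 is CH2 and C6 bears ring C (2,4-dihydroxyphenyl). The three stereocenters are contiguous, (1R,2S,6S): the C7 acyl group is cis to ring B on C2 and trans to ring C on C6. C6 has no neighbouring functional group, so it must be fixed in the ring-forming step together with C1; C2 can then be set from C1 only if a rigid element relays the information. C1 is α to the C7 ketone and lies between two aryl-bearing carbons; the cis C1/C2 relation is the less stable one, so it has to be made under kinetic control and C1 must not meet base once C7 is a ketone. Groups that will not survive rough treatment are the eight phenols, the prenyl group ortho to a phenol (chroman formation in protic acid), the C7 ketone flanked by ortho-hydroxyaryl groups (intramolecular ketal in acid), the 2′-hydroxychalcone (conjugate addition, reduction, flavanone closure) and the ring alkene (migration). The enabling feature is the 1,4-relation of C1 and C4: C7 is at the carboxyl oxidation level and C4 is the methyl-bearing alkene carbon, so an ester oxygen can tie C7 to C4. The resulting 2-oxabicyclo[2.2.2]octenone is the cycloadduct of pyranone 4 (C7, C1 to C4 and the methyl) with styrene 3 (C5, C6 and ring C), and its lactone bridge is also the allylic leaving group through which ring B later enters at C2 while the alkene moves to C3=C4.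

## Retrosynthesis

**22 from 20.** The eight aryl O–CH2 bonds of the methoxymethyl (MOM) ethers are cut last. Acetates or silyl ethers would not survive the hydroxide and organolithium steps, and benzyl ethers would need hydrogenolysis in the presence of three alkenes. MOM survives all steps and can be exchanged for labile silyl ethers (21) without protic acid. Precursor 20 has the full skeleton; the forward step must avoid protic acid and base.

**20 from 11 and 16.** The C7–ring A bond is cut, giving acid 11 (used as chloride 17) and bromide 16 (used as arylzinc 19, via aryllithium 18). Making the ketone at this late point keeps C1 non-enolisable during the basic enone synthesis. Zinc is chosen over lithium or magnesium because the enone of 11 must survive. Acid 11 lacks ring A and 16 is a three-step arene. The forward coupling must run without base and must select the acyl chloride over the enone.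

**11 from 10 and 2.** The enone Cα=Cβ bond is cut (Claisen–Schmidt). Aldehyde 2 is also the precursor of styrene 3, so one building block serves twice. Doing this on the carboxylate, not on a C7 ketone, removes the risk of epimerising C1. Acid 10 carries only a methyl ketone. The forward step must give the (E)-enone.

**10 from 6 and 9.** The C2–ring B bond is cut and the carboxyl oxygen is reconnected to C4, which returns the alkene to C2=C3 and gives bridged lactone 6 and iodide 9. An anti SN2′ opening (cuprate, or π-allylpalladium with an aryl metal) would put ring B trans to C7, so the forward step has to be a syn addition of the aryl group from the bridge face followed by β-oxygen elimination. Lactone 6 carries only ring C and has its three stereocenters locked in a bicycle; 9 is two steps from 7.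

**6 from 5.** No bond is cut; the enantiomers are separated. This is done at the cheapest chiral intermediate because pyranone 4 has only one donor site for a chiral Lewis acid, so catalytic control of the cycloaddition is not relied on.

**5 from 4 and 3.** C1–C6 and C4–C5 are cut. Compared with the other pairs of ring bonds, this cut uses a commercial diene, needs only ring C on a simple styrene and postpones rings A, B and D. The forward cycloaddition must join the CH2 end of 3 to the methyl-bearing carbon of 4, proceed endo and keep CO2.

**3 from 2 from 1.** The vinyl C=C is cut (Wittig) and the two MOM ethers are removed, leading to commercial 1.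

**9 from 8 from 7.** The MOM ethers and then the C–I bond between the two oxygens are removed, leading to commercial 7. Iodination precedes protection because the free chelated phenol directs it.

**16 from 15 from 13 from 12.** The C–Br bond, then the C–prenyl bond (made through aryllithium 14) and the MOM ethers are removed, leading to commercial 12. The forward bromination must select the arene over the prenyl alkene.

## Roads not taken

**Alternative 1:** C1–C6 and C2–C3 are cut instead. Ring B is the benzo ring of the 3-aroylcoumarin A1, whose lactone carbonyl is an extra carbon on C1, and ring C sits on the silyl diene A2.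
- Forward step: a normal-demand [4+2] gives the cis-fused adduct A3. Lactone opening with decarboxylation and protodesilylation with allyl shift would follow.
- Merits: the C2–ring B bond exists from the start. The 1,3-dicarbonyl dienophile can bind a chiral Lewis acid at two points, so absolute configuration could come from catalysis. No unprecedented metal step is needed.
- Weak points: in A3 the group on C1 that is cis to ring B is the lactone carbonyl, which is later lost, while the aroyl group that must stay is trans to ring B. The required C1 configuration therefore has to arise in a protonation after decarboxylation, which should favour the more stable trans isomer. The cinnamoyl enone of A1 is a second dienophile, the coumarin alkene is trisubstituted and must form a quaternary carbon, and A2 needs its own stereodefined synthesis.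
- Comparison: Alternative 1 is better in enantiocontrol and in how ring B is attached. The chosen plan sets against this that C1 is made once as a C–H stereocenter inside a bicycle and never re-formed, and that its partners 4 and 3 are commercial or two steps away.

**Alternative 2:** the C1–C2 bond is cut and an O–C4 bond restored, giving dihydropyran A4.
- Forward step: heating A4 triggers a Claisen ring contraction directly to the octakis-MOM ether A5, which is identical with 20.
- Merits: convergent and reagent-free, and the endgame after the key step is a single deprotection, shorter than in the chosen plan.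
- Weak points: the ring forces a twisted boat transition state, and the C2 configuration depends on which face of the styryl alkene bonds, with little bias. A4 itself needs a quaternary oxygen-bearing carbon cis to the ring C carbon as a single enantiomer, which is as hard as the original problem. Cycloreversion of A4 competes at the temperature needed.
- Comparison: the chosen plan derives each relation from a rigid bicycle (endo rule, bridge-face delivery) and starts from simple pieces, at the price of more steps after the key step.

**Alternative 3:** the C3=C4 bond is cut, giving the open-chain Weinreb amide A6 with a vinyl group on C2 and an isopropenyl group on C5.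
- Forward step: ring-closing metathesis with a ruthenium carbene catalyst gives the cyclohexene A7.
- Merits: this ring closure is more reliable than a high-pressure cycloaddition, and the stereocenters could be set by auxiliary or catalyst control without any resolution.
- Weak points: the ring closure creates no stereocenter. The whole C6/C1/C2 triad with two bulky arenes must be built in an open chain over several steps. The C2–H is benzylic and allylic and invites alkene migration by ruthenium hydrides. After A7 the route still needs ring A addition, ketal removal, a basic aldol condensation with the C7 ketone in place (C1 at risk) and deprotection.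
- Comparison: the chosen plan builds the ring and two stereo-relations in one step and the third in the next, and keeps C1 away from base. It has to set its resolution and one unprecedented ring opening against the greater predictability of Alternative 3.

Key step: step 3

Remark: compound 5 is a racemate and its SMILES shows the enantiomer that step 4 selects; from 6 onward every compound is a single enantiomer.

## Steps

Step 1
Reactants: 1 2,4-dihydroxybenzaldehyde
Product: 2 2,4-bis(methoxymethoxy)benzaldehyde
Conditions: NaH (2.4 equiv), MOMCl (2.4 equiv), DMF, 0 °C → rt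
Reagents that add atoms: chloromethyl methyl ether, COCCl
Why: Williamson-type O-alkylation of both phenoxides; the strong base is needed for the hydrogen-bonded 2-OH. MOM is chosen because it survives ylide, hydroxide, organolithium and organozinc steps.

Step 2
Reactants: 2 2,4-bis(methoxymethoxy)benzaldehyde
Product: 3 1-ethenyl-2,4-bis(methoxymethoxy)benzene
Conditions: Ph3PCH3Br (1.3 equiv), KOtBu (1.25 equiv), THF, 0 °C → rt
Reagents that add atoms: methyltriphenylphosphonium bromide, C[P+](c1ccccc1)(c1ccccc1)c1ccccc1.[Br-]
Why: Wittig methylenation of an aryl aldehyde; the MOM ethers are inert to the non-stabilised ylide.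

Step 3
Reactants: 4 6-methyl-2H-pyran-2-one; 3 1-ethenyl-2,4-bis(methoxymethoxy)benzene
Product: 5 racemic endo-8-[2,4-bis(methoxymethoxy)phenyl]-1-methyl-2-oxabicyclo[2.2.2]oct-5-en-3-one (aryl syn to the C5=C6 bridge)
Conditions: 3 (2 equiv), 2,6-di-tert-butyl-4-methylphenol (1 mol %), CH2Cl2, 1.3 GPa, 45 °C
Reagents that add atoms: none
Why: Concerted but asynchronous inverse-electron-demand Diels–Alder reaction: the nucleophilic CH2 terminus of 3 bonds to the methyl-bearing C6 of 4 (the vinylogous acceptor position; target C4–C5) and the benzylic carbon bonds to C3 next to the carbonyl (target C1–C6). The closest known reaction type is the thermal or high-pressure cycloaddition of 2-pyranones with styrenes and vinyl ethers, which gives isolable 2-oxabicyclo[2.2.2]octenones of this regiochemistry. The carbocycle closes as a six-membered ring in an intermolecular [4+2] across C3 and C6 of the diene, the former ester becoming the two-atom lactone bridge. The bridgeheads (target C1 and C4) are tied to each other by that bridge because the dienophile adds suprafacially to one face of the planar diene. C6 is set relative to them by endo approach, ring C lying under the diene carbons that become C2=C3 and away from the lactone bridge, which translates into the trans C1/C6 relation; pressure favours this more compact transition state. The step needs regio- and endo-selectivity and retention of CO2: the first follows from the matched polarisation of electron-rich 3 and electron-poor 4, the second from secondary overlap and the volume of activation, the third from working at 45 °C, far below the temperature of cycloreversion. Neither partner is chiral, so 5 forms as a racemate and the absolute configuration is fixed in step 4.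

Step 4
Reactants: 5 racemic endo lactone
Product: 6 (1S,4S,8S)-8-[2,4-bis(methoxymethoxy)phenyl]-1-methyl-2-oxabicyclo[2.2.2]oct-5-en-3-one
Conditions: preparative supercritical-fluid chromatography, cellulose tris(3,5-dimethylphenylcarbamate) phase, CO2/MeOH
Reagents that add atoms: none
Why: Resolution by chromatography on a chiral stationary phase; the rigid, compact lactone is a good candidate, and only two cheap steps of material are halved. The (1S,4S,8S) fraction is to be identified by vibrational circular dichroism against calculation before it is carried on.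

Step 5
Reactants: 7 1-(2,4-dihydroxyphenyl)ethan-1-one
Product: 8 1-(2,4-dihydroxy-3-iodophenyl)ethan-1-one
Conditions: I2 (0.4 equiv), HIO3 (0.2 equiv), EtOH/H2O, 35 °C
Reagents that add atoms: iodine, II; iodic acid, OI(=O)=O
Why: Electrophilic aromatic iodination with iodine oxidised in situ; bond fixation by the chelated 2-hydroxy ketone makes C3, between the two hydroxyl groups, the more nucleophilic of the two doubly activated positions.

Step 6
Reactants: 8 1-(2,4-dihydroxy-3-iodophenyl)ethan-1-one
Product: 9 1-[3-iodo-2,4-bis(methoxymethoxy)phenyl]ethan-1-one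
Conditions: NaH (2.4 equiv), MOMCl (2.4 equiv), DMF, 0 °C → rt
Reagents that add atoms: chloromethyl methyl ether, COCCl
Why: O-alkylation of both phenoxides; NaH overcomes the chelated and flanked 2-OH, and the aryl iodide and ketone are untouched.

Step 7
Reactants: 6 (1S,4S,8S)-lactone; 9 1-[3-iodo-2,4-bis(methoxymethoxy)phenyl]ethan-1-one
Product: 10 (1R,2S,6S)-2-[3-acetyl-2,6-bis(methoxymethoxy)phenyl]-6-[2,4-bis(methoxymethoxy)phenyl]-4-methylcyclohex-3-ene-1-carboxylic acid
Conditions: NiCl2(PPh3)2 (10 mol %), Zn powder (2.5 equiv), MeCN, 60 °C; then aq. citric acid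
Reagents that add atoms: none
Why: Proposed new method: oxidative addition of 9 to zerovalent nickel gives an arylnickel iodide that should add syn across the strained C2=C3 bond of 6 from the lactone-bridge face (the other face is covered by the endo ring C), aryl to the less hindered C2 and nickel to C3 next to the ring oxygen, where it is syn-periplanar to the allylic C4–O bond; β-oxygen elimination then opens the bridge, moves the alkene to C3=C4 and leaves ring B cis to the C1 carboxyl (C2 is set by the face of addition), and zinc returns divalent nickel to the zerovalent state; the closest known reaction type is the nickel-catalysed reductive arylative ring opening of 7-oxabenzonorbornadienes with aryl iodides and zinc, which gives cis-2-aryl-1,2-dihydronaphthols by the same sequence.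

Step 8
Reactants: 10 acetyl acid; 2 2,4-bis(methoxymethoxy)benzaldehyde
Product: 11 (1R,2S,6S)-2-{3-[(2E)-3-[2,4-bis(methoxymethoxy)phenyl]prop-2-enoyl]-2,6-bis(methoxymethoxy)phenyl}-6-[2,4-bis(methoxymethoxy)phenyl]-4-methylcyclohex-3-ene-1-carboxylic acid
Conditions: 2 (1.3 equiv), KOH (aq., excess), EtOH, 0 °C → rt; then cold dilute HCl to pH 4
Reagents that add atoms: none
Why: Claisen–Schmidt condensation of the methyl ketone with aldehyde 2; elimination of water gives the thermodynamically preferred (E)-enone. With C7 present as a carboxylate, hydroxide cannot enolise C1, so the cis C1/C2 relation is safe.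

Step 9
Reactants: 12 benzene-1,3-diol
Product: 13 1,3-bis(methoxymethoxy)benzene
Conditions: NaH (2.4 equiv), MOMCl (2.4 equiv), DMF, 0 °C → rt
Reagents that add atoms: chloromethyl methyl ether, COCCl
Why: Standard double O-alkylation; the MOM groups also serve as ortho-directing groups in the next step.

Step 10
Reactants: 13 1,3-bis(methoxymethoxy)benzene
Product: 15 1,3-bis(methoxymethoxy)-2-(3-methylbut-2-en-1-yl)benzene, via 2-lithio-1,3-bis(methoxymethoxy)benzene 14 (not isolated)
Conditions: n-BuLi, THF, 0 °C; CuBr·SMe2 (10 mol %), prenyl bromide, −78 °C → rt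
Reagents that add atoms: 1-bromo-3-methylbut-2-ene, CC(C)=CCBr
Why: Directed ortho-metalation at the position flanked by both MOM ethers, then copper-catalysed allylation of the aryllithium at the primary carbon of prenyl bromide.

Step 11
Reactants: 15 1,3-bis(methoxymethoxy)-2-(3-methylbut-2-en-1-yl)benzene
Product: 16 1-bromo-2,4-bis(methoxymethoxy)-3-(3-methylbut-2-en-1-yl)benzene
Conditions: NBS (1.0 equiv), MeCN, 0 °C, dark
Reagents that add atoms: N-bromosuccinimide, O=C1CCC(=O)N1Br
Why: Electrophilic aromatic bromination para to one alkoxy group and ortho to the other (the two open activated positions are equivalent); in a polar solvent without light the dialkoxyarene should react faster than the trisubstituted alkene.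

Step 12
Reactants: 11 chalcone acid; 16 1-bromo-2,4-bis(methoxymethoxy)-3-(3-methylbut-2-en-1-yl)benzene
Product: 20 (2E)-1-{3-[(1S,5S,6R)-6-[2,4-bis(methoxymethoxy)-3-(3-methylbut-2-en-1-yl)benzoyl]-5-[2,4-bis(methoxymethoxy)phenyl]-3-methylcyclohex-2-en-1-yl]-2,4-bis(methoxymethoxy)phenyl}-3-[2,4-bis(methoxymethoxy)phenyl]prop-2-en-1-one, via acid chloride 17 (not isolated), via aryllithium 18 (not isolated), via arylzinc chloride 19 (not isolated)
Conditions: 11, Me2C=C(Cl)NMe2, CH2Cl2, 0 °C; separately 16, n-BuLi, THF, −78 °C, then ZnCl2; combine, Pd(PPh3)4 (5 mol %), THF, 0 °C → rt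
Reagents that add atoms: none
Why: The α-chloroenamine makes the acyl chloride under neutral conditions, so MOM ethers and C1 are untouched; bromine–lithium exchange and transmetalation give an arylzinc that ignores the enone and the ketones. The Negishi acylation then forms the C7–ring A bond through an acylpalladium formed from zerovalent palladium, without base, so C1 keeps its configuration.

Step 13
Reactants: 20 octakis-MOM ether
Product: 22 (2E)-1-{3-[(1S,5S,6R)-6-[2,4-dihydroxy-3-(3-methylbut-2-en-1-yl)benzoyl]-5-(2,4-dihydroxyphenyl)-3-methylcyclohex-2-en-1-yl]-2,4-dihydroxyphenyl}-3-(2,4-dihydroxyphenyl)prop-2-en-1-one (the target), via octakis(trimethylsilyl) ether 21 (not isolated)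
Conditions: TMSOTf (24 equiv), 2,2′-bipyridyl (36 equiv), MeCN, 0 °C → rt; then H2O/MeOH, aq. NaHCO3
Reagents that add atoms: none
Why: Silyl triflate with 2,2′-bipyridyl converts aryl MOM ethers into aryl silyl ethers (the methoxymethyl cation is trapped by the bipyridyl), and water then cleaves the labile aryl trimethylsilyl ethers. No protic acid is present, so neither the prenyl group nor the C7 ketone should cyclise onto a phenol, and no base touches C1.

## Compound list

1 | 2,4-dihydroxybenzaldehyde | O=Cc1ccc(O)cc1O | starting material
2 | 2,4-bis(methoxymethoxy)benzaldehyde | O=Cc1ccc(OCOC)cc1OCOC | intermediate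
3 | 1-ethenyl-2,4-bis(methoxymethoxy)benzene | C=Cc1ccc(OCOC)cc1OCOC | intermediate
4 | 6-methyl-2H-pyran-2-one | CC1=CC=CC(=O)O1 | starting material
5 | racemic endo-8-[2,4-bis(methoxymethoxy)phenyl]-1-methyl-2-oxabicyclo[2.2.2]oct-5-en-3-one (aryl syn to the C5=C6 bridge; the enantiomer carried on is drawn) | O=C1[C@H]2C=C[C@@](C)(O1)C[C@@H]2c1ccc(OCOC)cc1OCOC | intermediate
6 | (1S,4S,8S)-8-[2,4-bis(methoxymethoxy)phenyl]-1-methyl-2-oxabicyclo[2.2.2]oct-5-en-3-one | O=C1[C@H]2C=C[C@@](C)(O1)C[C@@H]2c1ccc(OCOC)cc1OCOC | intermediate
7 | 1-(2,4-dihydroxyphenyl)ethan-1-one | CC(=O)c1ccc(O)cc1O | starting material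
8 | 1-(2,4-dihydroxy-3-iodophenyl)ethan-1-one | CC(=O)c1ccc(O)c(I)c1O | intermediate
9 | 1-[3-iodo-2,4-bis(methoxymethoxy)phenyl]ethan-1-one | CC(=O)c1ccc(OCOC)c(I)c1OCOC | intermediate
10 | (1R,2S,6S)-2-[3-acetyl-2,6-bis(methoxymethoxy)phenyl]-6-[2,4-bis(methoxymethoxy)phenyl]-4-methylcyclohex-3-ene-1-carboxylic acid | OC(=O)[C@H]1[C@@H](c2c(OCOC)ccc(C(C)=O)c2OCOC)C=C(C)C[C@@H]1c1ccc(OCOC)cc1OCOC | intermediate
11 | (1R,2S,6S)-2-{3-[(2E)-3-[2,4-bis(methoxymethoxy)phenyl]prop-2-enoyl]-2,6-bis(methoxymethoxy)phenyl}-6-[2,4-bis(methoxymethoxy)phenyl]-4-methylcyclohex-3-ene-1-carboxylic acid | OC(=O)[C@H]1[C@@H](c2c(OCOC)ccc(C(=O)/C=C/c3ccc(OCOC)cc3OCOC)c2OCOC)C=C(C)C[C@@H]1c1ccc(OCOC)cc1OCOC | intermediate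
12 | benzene-1,3-diol (resorcinol) | Oc1cccc(O)c1 | starting material
13 | 1,3-bis(methoxymethoxy)benzene | COCOc1cccc(OCOC)c1 | intermediate
14 | [2,6-bis(methoxymethoxy)phenyl]lithium | [Li]c1c(OCOC)cccc1OCOC | intermediate (not isolated)
15 | 1,3-bis(methoxymethoxy)-2-(3-methylbut-2-en-1-yl)benzene | CC(C)=CCc1c(OCOC)cccc1OCOC | intermediate
16 | 1-bromo-2,4-bis(methoxymethoxy)-3-(3-methylbut-2-en-1-yl)benzene | CC(C)=CCc1c(OCOC)ccc(Br)c1OCOC | intermediate
17 | acid chloride of 11, (1R,2S,6S) | ClC(=O)[C@H]1[C@@H](c2c(OCOC)ccc(C(=O)/C=C/c3ccc(OCOC)cc3OCOC)c2OCOC)C=C(C)C[C@@H]1c1ccc(OCOC)cc1OCOC | intermediate (not isolated)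
18 | [2,4-bis(methoxymethoxy)-3-(3-methylbut-2-en-1-yl)phenyl]lithium | [Li]c1ccc(OCOC)c(CC=C(C)C)c1OCOC | intermediate (not isolated)
19 | chloro[2,4-bis(methoxymethoxy)-3-(3-methylbut-2-en-1-yl)phenyl]zinc | Cl[Zn]c1ccc(OCOC)c(CC=C(C)C)c1OCOC | intermediate (not isolated)
20 | octakis(methoxymethyl) ether of the target, (1R,2S,6S) in the numbering used here | CC(C)=CCc1c(OCOC)ccc(C(=O)[C@H]2[C@@H](c3c(OCOC)ccc(C(=O)/C=C/c4ccc(OCOC)cc4OCOC)c3OCOC)C=C(C)C[C@@H]2c2ccc(OCOC)cc2OCOC)c1OCOC | intermediate
21 | octakis(trimethylsilyl) ether of the target | CC(C)=CCc1c(O[Si](C)(C)C)ccc(C(=O)[C@H]2[C@@H](c3c(O[Si](C)(C)C)ccc(C(=O)/C=C/c4ccc(O[Si](C)(C)C)cc4O[Si](C)(C)C)c3O[Si](C)(C)C)C=C(C)C[C@@H]2c2ccc(O[Si](C)(C)C)cc2O[Si](C)(C)C)c1O[Si](C)(C)C | intermediate (not isolated)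
22 | (2E)-1-{3-[(1S,5S,6R)-6-[2,4-dihydroxy-3-(3-methylbut-2-en-1-yl)benzoyl]-5-(2,4-dihydroxyphenyl)-3-methylcyclohex-2-en-1-yl]-2,4-dihydroxyphenyl}-3-(2,4-dihydroxyphenyl)prop-2-en-1-one | CC(C)=CCc1c(O)ccc(C(=O)[C@H]2[C@@H](c3c(O)ccc(C(=O)/C=C/c4ccc(O)cc4O)c3O)C=C(C)C[C@@H]2c2ccc(O)cc2O)c1O | target

## Step count and risks

Total step count: 13. Longest linear sequence: 8 steps (steps 1, 2, 3, 4, 7, 8, 12, 13).

**Step 7 (Proposed new method).**
- What may go wrong: zerovalent nickel may ionise the allylic C4–O bond before the arylnickel adds, which would deliver the aryl group trans to C7 or simply reduce the lactone. Addition with the reverse regiochemistry would strand nickel on C2 with nothing to eliminate and end in hydroarylation. Insertion of the di-ortho-substituted aryl group may be slow enough for dehalogenation of 9 to win.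
- Fallback (known chemistry, carbamate-directed syn SN2′ substitution by an arylcopper reagent), from 6 back to 10: K2CO3 in MeOH at 0 °C opens 6 to the hydroxy ester F1, and PhNCO with catalytic DBU gives the N-phenylcarbamate F2. Iodide 9 is ketalised (1,2-bis(trimethylsilyloxy)ethane, catalytic TMSOTf, −78 °C) to the dioxolane F3, which is converted into the arylcopper reagent (n-BuLi, −78 °C, then CuI). Deprotonation of F2 with MeLi and addition of this reagent should deliver ring B to C2 on the face of the departing oxygen and give the ester F4. Wet acetone with pyridinium p-toluenesulfonate removes the ketal to give the keto ester F5, and Me3SnOH in 1,2-dichloroethane cleaves the methyl ester to rejoin the route at 10.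

**Step 3 (key step).**
- What may go wrong: too little reactivity of the unactivated, methyl-donated pyranone even under pressure, radical or cationic polymerisation of the electron-rich styrene, and erosion of endo selectivity.
- Fallback, from 4 back to 5: bromination of 4 (Br2 in CH2Cl2, then Et3N) gives 3-bromo-6-methyl-2H-pyran-2-one F6. This more reactive ambiphilic diene should add 3 thermally (toluene, 90 °C) to the bromo lactone F7. Bu3SnH with azobisisobutyronitrile removes the bridgehead bromine (a bridgehead radical cannot invert) and returns 5.

**Step 12.**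
- What may go wrong: attack of a neighbouring MOM oxygen of ring B or ring C on the acyl chloride with lactone closure, decarbonylation of the hindered acylpalladium, and slow transmetalation.
- Fallback, from 11 back to 20: 2,2′-dipyridyl disulfide and PPh3 convert 11 under neutral conditions into the S-(pyridin-2-yl) thioester F8, a milder acyl donor. PdCl2(PPh3)2-catalysed Fukuyama coupling with arylzinc 19 then gives 20.

**Step 13.**
- What may go wrong: incomplete exchange of the eight MOM groups leaving partly protected mixtures, and traces of triflic acid starting chroman or ketal formation during work-up.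
- Fallback, from 20 to 22: TESOTf with 2,2′-bipyridyl gives the stable octakis(triethylsilyl) ether F9, which can be purified. KHF2 in MeOH at rt then frees the phenols to give 22.

**Step 4.**
- What may go wrong: poor separation or throughput on the chiral phase, and misassignment of the absolute configuration.
- Fallback, from 5 back to 10: racemic 5 is taken through step 7 to the racemic acid F10, and the 1-phenylethylammonium salt F11 is crystallised (using whichever enantiomer of the amine gives the less soluble salt with the wanted acid). Dilute citric acid liberates 10, and an X-ray structure of the salt gives the configuration.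

## Further compounds

F1 | step 7 | methyl (1S,4S,6S)-6-[2,4-bis(methoxymethoxy)phenyl]-4-hydroxy-4-methylcyclohex-2-ene-1-carboxylate | COC(=O)[C@H]1C=C[C@@](C)(O)C[C@@H]1c1ccc(OCOC)cc1OCOC
F2 | step 7 | N-phenylcarbamate of F1 | COC(=O)[C@H]1C=C[C@@](C)(OC(=O)Nc2ccccc2)C[C@@H]1c1ccc(OCOC)cc1OCOC
F3 | step 7 | 2-[3-iodo-2,4-bis(methoxymethoxy)phenyl]-2-methyl-1,3-dioxolane | CC1(c2ccc(OCOC)c(I)c2OCOC)OCCO1
F4 | step 7 | methyl (1R,2S,6S)-2-[2,6-bis(methoxymethoxy)-3-(2-methyl-1,3-dioxolan-2-yl)phenyl]-6-[2,4-bis(methoxymethoxy)phenyl]-4-methylcyclohex-3-ene-1-carboxylate | COC(=O)[C@H]1[C@@H](c2c(OCOC)ccc(C3(C)OCCO3)c2OCOC)C=C(C)C[C@@H]1c1ccc(OCOC)cc1OCOC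
F5 | step 7 | methyl ester of 10 | COC(=O)[C@H]1[C@@H](c2c(OCOC)ccc(C(C)=O)c2OCOC)C=C(C)C[C@@H]1c1ccc(OCOC)cc1OCOC
F6 | step 3 | 3-bromo-6-methyl-2H-pyran-2-one | CC1=CC=C(Br)C(=O)O1
F7 | step 3 | racemic endo-4-bromo-8-[2,4-bis(methoxymethoxy)phenyl]-1-methyl-2-oxabicyclo[2.2.2]oct-5-en-3-one (the enantiomer leading to 6 is drawn) | O=C1[C@@]2(Br)C=C[C@@](C)(O1)C[C@@H]2c1ccc(OCOC)cc1OCOC
F8 | step 12 | S-(pyridin-2-yl) thioester of 11 | O=C(Sc1ccccn1)[C@H]1[C@@H](c2c(OCOC)ccc(C(=O)/C=C/c3ccc(OCOC)cc3OCOC)c2OCOC)C=C(C)C[C@@H]1c1ccc(OCOC)cc1OCOC
F9 | step 13 | octakis(triethylsilyl) ether of the target | CC(C)=CCc1c(O[Si](CC)(CC)CC)ccc(C(=O)[C@H]2[C@@H](c3c(O[Si](CC)(CC)CC)ccc(C(=O)/C=C/c4ccc(O[Si](CC)(CC)CC)cc4O[Si](CC)(CC)CC)c3O[Si](CC)(CC)CC)C=C(C)C[C@@H]2c2ccc(O[Si](CC)(CC)CC)cc2O[Si](CC)(CC)CC)c1O[Si](CC)(CC)CC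
F10 | step 4 | racemic 10 (the wanted enantiomer is drawn) | OC(=O)[C@H]1[C@@H](c2c(OCOC)ccc(C(C)=O)c2OCOC)C=C(C)C[C@@H]1c1ccc(OCOC)cc1OCOC
F11 | step 4 | 1-phenylethylammonium salt of 10 (hand of the amine not drawn) | [O-]C(=O)[C@H]1[C@@H](c2c(OCOC)ccc(C(C)=O)c2OCOC)C=C(C)C[C@@H]1c1ccc(OCOC)cc1OCOC.CC([NH3+])c1ccccc1
A1 | alternative 1 | 3-[2,4-bis(methoxymethoxy)-3-(3-methylbut-2-en-1-yl)benzoyl]-8-[(2E)-3-[2,4-bis(methoxymethoxy)phenyl]prop-2-enoyl]-5-(methoxymethoxy)-2H-chromen-2-one | O=C1Oc2c(C(=O)/C=C/c3ccc(OCOC)cc3OCOC)ccc(OCOC)c2C=C1C(=O)c1ccc(OCOC)c(CC=C(C)C)c1OCOC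
A2 | alternative 1 | (1E,3E)-1-[2,4-bis(methoxymethoxy)phenyl]-3-methyl-4-(trimethylsilyl)buta-1,3-diene | COCOc1ccc(/C=C/C(C)=C/[Si](C)(C)C)c(OCOC)c1
A3 | alternative 1 | cis-fused allylsilane lactone adduct | O=C3Oc4c(C(=O)/C=C/c6ccc(OCOC)cc6OCOC)ccc(OCOC)c4[C@@H]5[C@@]3(C(=O)c7ccc(OCOC)c(CC=C(C)C)c7OCOC)[C@@H](c8ccc(OCOC)cc8OCOC)C=C(C)[C@H]5[Si](C)(C)C
A4 | alternative 2 | 6-(ring A)-4-(ring C)-2-methyl-2-[(E)-2-(ring B)ethenyl]-3,4-dihydro-2H-pyran, all phenols as MOM ethers, ring C cis to the styryl group | C[C@@]1(/C=C/c2c(OCOC)ccc(C(=O)/C=C/c3ccc(OCOC)cc3OCOC)c2OCOC)C[C@H](c2ccc(OCOC)cc2OCOC)C=C(c2ccc(OCOC)c(CC=C(C)C)c2OCOC)O1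
A5 | alternative 2 | octakis(methoxymethyl) ether of the target (identical with 20) | CC(C)=CCc1c(OCOC)ccc(C(=O)[C@H]2[C@@H](c3c(OCOC)ccc(C(=O)/C=C/c4ccc(OCOC)cc4OCOC)c3OCOC)C=C(C)C[C@@H]2c2ccc(OCOC)cc2OCOC)c1OCOC
A6 | alternative 3 | open-chain Weinreb amide with the C2 vinyl and C5 isopropenyl groups | CON(C)C(=O)[C@@H]([C@@H](c1c(OCOC)ccc(C2(C)OCCO2)c1OCOC)C=C)[C@@H](c1ccc(OCOC)cc1OCOC)CC(C)=C
A7 | alternative 3 | cyclohexene Weinreb amide with rings B and C in place | CON(C)C(=O)[C@H]1[C@@H](c2c(OCOC)ccc(C3(C)OCCO3)c2OCOC)C=C(C)C[C@@H]1c1ccc(OCOC)cc1OCOC
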